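## Structural features

The target is a labdane-type diester on a trans-fused decalin. Ring A is saturated and carries the C4 gem-dimethyl group; ring B holds the C6=C7 alkene; the rings share C5 (H) and the quaternary C10 (methyl C20). Ring B carries a methyl ester (C17) on C8 and, on C9, a two-carbon tether (C11–C12) to a trisubstituted (13E)-enoate whose C13 also bears the acetoxymethyl carbon C16. Four stereocentres stand in a row, C5–C10–C9–C8: H-5 and C20 are trans, the C9 chain is equatorial and on the face of C20, and the C8 ester is equatorial and trans to the C9 chain (5R,8S,9R,10S). The fragile points are the C8 hydrogen (allylic and α to an ester, so base can epimerise it or pull C6=C7 into conjugation), the allylic acetate and the enoate geometry. The real difficulty is the quaternary C10 wedged between C5 and C9, together with an alkene that must stay out of conjugation with C17. The key step exploits that C9 and C8 are neighbours each bearing a carbon that can travel at carbonyl level: C11–C9–C8–C17 is the skeleton of a 4-oxobut-2-enoate, C10 can be delivered as a tertiary radical from a ring-A C1=C10 alkene, and C7 can be the aldehyde onto which ring B closes.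

## Logic of the disconnections

**23 ⇒ 22.** The C16–O bond of the acetate is cut last. The acetate is the group least suited to aqueous base and palladium, so it goes on after the coupling. The forward acylation must leave C8–H alone.

**22 ⇒ 18 + 20.** The C12–C13 bond (sp3–sp2) is cut. This separates the decalin core, with a vinyl group on C9, from a four-carbon piece whose alkene geometry is already fixed. The gain is convergence and an (E) geometry that does not rest on olefination of a ketone. The forward step needs hydroboration of the vinyl group in the presence of C6=C7, coupling with retention, and a base mild enough for C8–H.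

**20 ⇒ 19.** The C13–I and C14–H bonds are removed, leaving an ynoate. The forward anti addition of HI must put iodine cis to the ester.

**18 ⇒ 15 (through 17 and 16).** C17 is taken back from ester to primary alcohol. An ester on C8 would make C8–H acidic while the alkene and the vinyl group are installed. The forward oxidation must pass the aldehyde stage without enolisation.

**15 ⇒ 13 ⇒ 12.** The C11=C12 bond is cut (one-carbon olefination), C11 is raised to carboxyl level and the C17 oxygen is closed onto it. Within the lactone ring C11 and C17 differ in oxidation level, so no protecting group is needed. The forward steps must stop at the lactol and open the ring by methylenation without epimerising C9.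

**12 ⇒ 10 (through 11).** The C6=C7 alkene is traced back to a C7 hydroxyl group. The alkene is made while C17 is at alcohol level, so C8–H is not acidic. The forward elimination must be syn and go to C6; the cis relation of O-7 and C17 ensures this, because C8 then has no cis hydrogen.

**10 ⇒ 8 (through 9).** The lactone C–O bond is opened and C17 returned to aldehyde level. The forward step must reduce only the aldehyde and close the trans-fused lactone.

**8 ⇒ 5 + 6 (through 7).** The C9–C10 and C7–C8 bonds are cut. This removes ring B, three ring stereocentres and both carbonyl-level carbons at once, leaving a monocyclic aldehyde and a four-carbon acceptor. The forward step must build the quaternary carbon trans to the C5 arm, add to C9 and not C8 of the acceptor, and close the ring by aldol addition.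

**5 ⇒ 4 ⇒ 2 (through 3).** The C5–C6 bond is cut in the sense of a [3,3] shift. The two-carbon arm and the C5 stereocentre then derive from a carbinol centre three atoms away. The forward rearrangement must transfer chirality across the ring face and form a bond next to the gem-dimethyl carbon; the ester must then be reduced only to the aldehyde.

**2 ⇒ 1.** The carbinol C–H bond is cut. The single stereocentre from which all others follow is set by enantioselective reduction of an achiral enone.

## Other disconnections considered

**Alternative 1:** The cut runs through C5–C10 and C6=C7 and opens both rings to the acyclic keto enal A2.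
- Forward step: a chiral secondary amine would form the enamine of the C6 aldehyde; C5 would add to C10 of the β,β-disubstituted enone (ring A, quaternary centre); the methyl ketone carbon C7 would then condense with C6 to give enone A1.
- In its favour: both rings and the C5/C10 pair come from an achiral chain under catalyst control, and no metal is needed. The C6=C7 alkene is born in its final place, so the regiochemical question of step 6 does not arise; on this point it is the better plan.
- Against it here: the Michael step must make a quaternary carbon at a doubly β-substituted enone, with an enamine carbon next to the quaternary C4. Amine catalysis is weak and reversible for that combination. A1 also lacks C17 and every side-chain carbon, so C9 would need alkylation next to C10 and the C8 carbonyl would need conversion into CH–CO2Me with trans control, on an enone whose C5 hydrogen is vinylogously acidic.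
- Comparison: structurally, the chosen step delivers C8, C9 and C10 with C11 and C17 attached, whereas A1 delivers only C5 and C10. Mechanistically the two are equals in concept (conjugate addition, then aldol closure), but a radical tolerates the congestion at C10 better. In step count the way to A2 is about as long as the way to 5, while the way from A1 to the target needs more C–C bond formations than the way from 8.

**Alternative 2:** The cut removes C8 as a one-carbon unit (C7–C8 and C8–C9), leaving the trans-fused hydrindene A4 with a C7=C9 alkene and the butenyl chain on C9.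
- Forward step: dibromocarbene (CHBr3, KOt-Bu) would cyclopropanate the ring alkene; electrocyclic opening with loss of bromide (heat or AgClO4) and of the C6 proton would enlarge the ring to bromodiene A3.
- In its favour: C8 arrives as an sp2 carbon bearing bromine, which palladium-catalysed methoxycarbonylation would turn into C17 at ester level. No exchange of oxidation levels between C11 and C17 (steps 5 to 10 of the chosen plan) is needed; here it is the better plan. Carbons C11 to C14 are already on C9, and a terminal alkene is the side-chain handle, as in the chosen plan (equal).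
- Against it here: A4 is a strained trans-hydrindene with the alkene next to the ring fusion, much harder to reach as one enantiomer than 5. The carbene must prefer the hindered ring alkene next to C10 over the terminal alkene. The key step sets no stereocentre, so C9 and C8 would come later from hydride delivery to C9 and kinetic protonation at C8 of a tetrasubstituted C8=C9 bond, with C6=C7 kept in place.
- Comparison: both plans take ring A and C5 from the precursor (equal), but the chosen step creates the C8, C9 and C10 centres while closing ring B and this one creates none. Mechanistically it is a cationic ring expansion against a radical–polar cascade. After the key step the step counts would be close; before it this plan is clearly longer.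

**Alternative 3:** The cut runs through C9–C10 and C5=C6; ring B is annulated onto the ring-A ketone A8 in the Robinson sense.
- Forward step: the enol silane A6 (from A8) would add through C10 to C9 of the alkylidene acetoacetate A7, held as a chelate by a Lewis acid (TiCl4, or Cu(OTf)2 with a chiral bis(oxazoline)). The acetyl methyl carbon C6 would then condense with the C5 carbonyl to give enone A5.
- In its favour: it forms the same C9–C10 bond, but C17 enters as the methyl ester on C8 and the chain is already on C9. No redox exchange is needed, which is better than the chosen plan. A6 and A7 are each about one step from catalogue materials, so the way to the key step is shorter than the three steps to 5 (also better).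
- Against it here: the configuration at C10 would depend on a chiral Lewis acid controlling a tetrasubstituted enol silane that forms a quaternary carbon. The closing condensation must attack a carbonyl flanked by two quaternary carbons (C4, C10), with retro-Michael cleavage competing. C5 is not set and the C7 carbonyl remains, so 1,2-reduction and a reductive allylic transposition would be needed to reach trans H-5 and C6=C7. C8 lies between two carbonyl groups and would epimerise freely.
- Comparison: the plans are equal in joining the fragments at C9–C10 and closing ring B in one operation. The chosen plan closes onto an unhindered aldehyde and brings C5 in already set. Mechanistically it is a polar Mukaiyama–Michael addition against a radical addition that is less sensitive to crowding at C10. It would be shorter before the key step and about equal after, since the saved redox steps are spent on C5/C7 and on a terminal alkene that must still be oxidised at C13, oxygenated at C16 and olefinated with less firm geometry control than step 12.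

Key step: step 4

**Remarks and assumptions**
- Numbering: carbons are numbered as in the labdane skeleton of the target (C1–C10 decalin, C11–C16 side chain, C17 on C8, C18/C19 on C4, C20 on C10).
- Correction to the side arm: ring B needs a two-carbon arm (C6, C7) on C5. An arm made by degrading an ionone through the acrylic acid and two reductions would have three carbons and would close a seven-membered ring. Aldehyde 5 is therefore built by Claisen rearrangement, which also avoids a resolution.
- Assumption: 1, 6 and 19 are taken as catalogue compounds.
- Assumption: the aldol closure is taken to give the C7 epimer with the hydroxyl axial and cis to C17; the fallback for step 6 does not depend on this.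

## Route

**Step 1**
Reactants: 1 2,4,4-trimethylcyclohex-2-en-1-one
Product: 2 (S)-2,4,4-trimethylcyclohex-2-en-1-ol
Conditions: (R)-2-methyl-CBS-oxazaborolidine (10 mol %), BH3·SMe2, THF, −20 °C; MeOH, aqueous work-up
Reagents that add atoms: none
Why: Corey–Bakshi–Shibata reduction; the oxazaborolidine binds the carbonyl oxygen anti to the larger, methyl-substituted alkenyl arm, so hydride reaches one face and the catalyst sets the (S)-carbinol centre. 1,2-Reduction of the enone is faster than hydroboration of the hindered trisubstituted alkene.

**Step 2**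
Reactants: 2 (S)-2,4,4-trimethylcyclohex-2-en-1-ol
Product: 4 ethyl 2-[(1R)-2,6,6-trimethylcyclohex-2-en-1-yl]acetate, via mixed ketene acetal 3 (not isolated)
Conditions: MeC(OEt)3 (excess), EtCO2H (cat.), 140 °C, EtOH distilled off
Reagents that add atoms: triethyl orthoacetate, CC(OCC)(OCC)OCC
Why: Johnson–Claisen rearrangement; acid-catalysed exchange gives ketene acetal 3, whose [3,3] shift forms C5–C6 on the ring face that the C–O bond leaves (suprafacial 1,3-chirality transfer). The (S)-carbinol thus becomes the (R)-configured C5 next to the gem-dimethyl carbon, and the alkene moves to C1=C10.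

**Step 3**
Reactants: 4 ethyl 2-[(1R)-2,6,6-trimethylcyclohex-2-en-1-yl]acetate
Product: 5 2-[(1R)-2,6,6-trimethylcyclohex-2-en-1-yl]acetaldehyde
Conditions: i-Bu2AlH (1.1 equiv), CH2Cl2, −78 °C; aqueous potassium sodium tartrate
Reagents that add atoms: none
Why: Partial reduction of an unhindered ester with i-Bu2AlH at −78 °C stops at the aluminium hemiacetal, which releases the aldehyde on work-up. C5 is not α to the carbonyl group and cannot epimerise.

**Step 4**
Reactants: 5 2-[(1R)-2,6,6-trimethylcyclohex-2-en-1-yl]acetaldehyde; 6 methyl (E)-4-oxobut-2-enoate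
Product: 8 methyl (1R,2R,3S,4aR,8aR)-2-formyl-3-hydroxy-5,5,8a-trimethyldecahydronaphthalene-1-carboxylate, via iron enolate 7 (not isolated)
Conditions: Fe(acac)3 (0.5 equiv), PhSiH3, 6 (2 equiv), EtOH/(CH2OH)2, 0 °C to rt
Reagents that add atoms: none
Why: Fe(acac)3 and PhSiH3 in ethanol give an iron hydride that transfers a hydrogen atom to C1 of the trisubstituted alkene of 5 (MHAT), leaving the tertiary C10 radical. This nucleophilic radical adds to C9 of 6, the carbon β to the formyl group (Giese addition); the α-formyl radical is reduced by divalent iron to the trivalent iron enolate 7, and C8 of 7 adds to the C7 aldehyde. The closest known reaction type is the iron-hydride-initiated radical–polar crossover annulation of alkenyl aldehydes with enals (radical conjugate addition with reductive aldol termination). Ring B closes in the 6-(enolexo)-exo-trig mode through a chair. At C10 the acceptor approaches trans to the C5 side arm and away from the axial C4 methyl group, which gives the trans ring fusion with C5 carried unchanged from 5. C9 and C8 are both α to a carbonyl group and take the trans-diequatorial arrangement in the chair, which is also the thermodynamic one. The C7 hydroxyl is expected cis to the formyl group from an iron-bridged aldolate and is removed in step 6. The step needs addition at C9 rather than C8 of 6, secured by the formyl group being the stronger acceptor, and hydrogen transfer to the electron-rich ring alkene rather than to the electron-poor alkene of 6, which is the normal preference of MHAT.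

**Step 5**
Reactants: 8 methyl (1R,2R,3S,4aR,8aR)-2-formyl-3-hydroxy-5,5,8a-trimethyldecahydronaphthalene-1-carboxylate
Product: 10 (3aS,4S,5aR,9aR,9bR)-4-hydroxy-6,6,9a-trimethyldecahydronaphtho[1,2-c]furan-1(3H)-one, via diol ester 9 (not isolated)
Conditions: NaBH4, MeOH, 0 °C; AcOH quench, solvent exchange; TsOH·H2O (cat.), toluene, 60 °C
Reagents that add atoms: none
Why: Chemoselective borohydride reduction of the aldehyde beside the methyl ester, then acid-catalysed lactonisation (5-exo-trig transesterification) of the new C17 alcohol onto the trans-vicinal C11 ester, driven by loss of methanol. The lactone ties C11 and C17 together at different oxidation levels; no stereocentre is touched, and the axial C7 hydroxyl cannot reach C11.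

**Step 6**
Reactants: 10 (3aS,4S,5aR,9aR,9bR)-4-hydroxy-6,6,9a-trimethyldecahydronaphtho[1,2-c]furan-1(3H)-one
Product: 12 (3aS,5aR,9aR,9bR)-6,6,9a-trimethyl-3a,5a,6,7,8,9,9a,9b-octahydronaphtho[1,2-c]furan-1(3H)-one, via sulfamate salt 11 (not isolated)
Conditions: methyl N-(triethylammoniosulfonyl)carbamate (Burgess reagent), toluene, 70 °C
Reagents that add atoms: none
Why: Burgess dehydration, a thermal syn-elimination of sulfamate 11 through a cyclic transition state. The C7 oxygen is axial and cis to C17, so C8 has no cis hydrogen and the only syn β-hydrogen is the equatorial one on C6, which places the alkene at C6=C7. The medium is neutral and C17 is at alcohol level, so neither C8–H nor the C9 hydrogen α to the lactone is disturbed.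

**Step 7**
Reactants: 12 (3aS,5aR,9aR,9bR)-6,6,9a-trimethyl-3a,5a,6,7,8,9,9a,9b-octahydronaphtho[1,2-c]furan-1(3H)-one
Product: 13 (3aS,5aR,9aR,9bR)-6,6,9a-trimethyl-1,3,3a,5a,6,7,8,9,9a,9b-decahydronaphtho[1,2-c]furan-1-ol (both anomers)
Conditions: i-Bu2AlH (1.1 equiv), CH2Cl2, −78 °C; aqueous potassium sodium tartrate
Reagents that add atoms: none
Why: Lactone-to-lactol reduction; the tetrahedral aluminium intermediate is held in the five-membered ring at −78 °C, so reduction stops at C11 aldehyde level. The isolated alkene is inert and C9 keeps its configuration.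

**Step 8**
Reactants: 13 (3aS,5aR,9aR,9bR)-6,6,9a-trimethyl-1,3,3a,5a,6,7,8,9,9a,9b-decahydronaphtho[1,2-c]furan-1-ol
Product: 15 [(1R,2S,4aR,8aS)-1-ethenyl-5,5,8a-trimethyl-1,2,4a,5,6,7,8,8a-octahydronaphthalen-2-yl]methanol, via open hydroxy aldehyde 14 (not isolated)
Conditions: Ph3PCH3Br, KOt-Bu (excess), THF, 0 °C to 50 °C
Reagents that add atoms: methyltriphenylphosphonium bromide, C[P+](c1ccccc1)(c1ccccc1)c1ccccc1.[Br-]
Why: Wittig methylenation of a lactol; the ring-opened hydroxy aldehyde 14 is olefinated at C11 and the C17 oxygen is released as the free primary alcohol, so one step makes the C9 vinyl group and uncovers C17. The equatorial C9 aldehyde is the more stable epimer, so the basic ylide is not expected to change C9.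

**Step 9**
Reactants: 15 [(1R,2S,4aR,8aS)-1-ethenyl-5,5,8a-trimethyl-1,2,4a,5,6,7,8,8a-octahydronaphthalen-2-yl]methanol
Product: 17 (1R,2S,4aR,8aS)-1-ethenyl-5,5,8a-trimethyl-1,2,4a,5,6,7,8,8a-octahydronaphthalene-2-carboxylic acid, via aldehyde 16 (not isolated)
Conditions: TEMPO (20 mol %), PhI(OAc)2 (2.2 equiv), MeCN/H2O, rt
Reagents that add atoms: water, O
Why: Nitroxyl-catalysed oxidation of a primary alcohol through aldehyde 16 and its hydrate to the acid, in weakly acidic medium without base. C8, now allylic and α to a carbonyl group, should neither epimerise nor let C6=C7 move into conjugation; both alkenes are inert to the oxoammonium salt.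

**Step 10**
Reactants: 17 (1R,2S,4aR,8aS)-1-ethenyl-5,5,8a-trimethyl-1,2,4a,5,6,7,8,8a-octahydronaphthalene-2-carboxylic acid
Product: 18 methyl (1R,2S,4aR,8aS)-1-ethenyl-5,5,8a-trimethyl-1,2,4a,5,6,7,8,8a-octahydronaphthalene-2-carboxylate
Conditions: Me3SiCHN2, MeOH/toluene, 0 °C
Reagents that add atoms: trimethylsilyldiazomethane, C[Si](C)(C)C=[N+]=[N-]
Why: Esterification with trimethylsilyldiazomethane in methanol (proton transfer, then O-methylation) is neutral and fast, so the base-sensitive C8 centre is not exposed.

**Step 11**
Reactants: 19 methyl 4-hydroxybut-2-ynoate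
Product: 20 methyl (2Z)-4-hydroxy-3-iodobut-2-enoate
Conditions: NaI, AcOH (2 equiv), MeCN, 80 °C
Reagents that add atoms: sodium iodide, [Na+].[I-]
Why: Hydroiodination of an ynoate; iodide adds to C13 in the conjugate sense and protonation is anti, giving the (Z)-β-iodoenoate with iodine cis to the ester. This fixes the later (13E) geometry; the hydroxymethyl group is trans to the ester and cannot lactonise.

**Step 12**
Reactants: 18 methyl (1R,2S,4aR,8aS)-1-ethenyl-5,5,8a-trimethyl-1,2,4a,5,6,7,8,8a-octahydronaphthalene-2-carboxylate; 20 methyl (2Z)-4-hydroxy-3-iodobut-2-enoate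
Product: 22 methyl (1R,2S,4aR,8aS)-1-[(3E)-3-(hydroxymethyl)-5-methoxy-5-oxopent-3-en-1-yl]-5,5,8a-trimethyl-1,2,4a,5,6,7,8,8a-octahydronaphthalene-2-carboxylate, via B-alkyl-9-BBN 21 (not isolated)
Conditions: 9-BBN, THF, 0 °C to rt; then 20, PdCl2(dppf) (5 mol %), AsPh3, aq. K3PO4, DMF, rt
Reagents that add atoms: none
Why: Hydroboration with 9-BBN is selective for the terminal vinyl group over the cis-disubstituted ring alkene and puts boron on C12. B-alkyl Suzuki–Miyaura coupling of 21 with the β-iodoenoate forms C12–C13 with retention, so the ester ends cis to the C12 chain (13E); phosphate at room temperature is chosen to spare C8–H.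

**Step 13**
Reactants: 22 methyl (1R,2S,4aR,8aS)-1-[(3E)-3-(hydroxymethyl)-5-methoxy-5-oxopent-3-en-1-yl]-5,5,8a-trimethyl-1,2,4a,5,6,7,8,8a-octahydronaphthalene-2-carboxylate
Product: 23 methyl (1R,2S,4aR,8aS)-1-[(3E)-3-(acetoxymethyl)-5-methoxy-5-oxopent-3-en-1-yl]-5,5,8a-trimethyl-1,2,4a,5,6,7,8,8a-octahydronaphthalene-2-carboxylate
Conditions: Ac2O, pyridine, DMAP (cat.), CH2Cl2, 0 °C to rt
Reagents that add atoms: acetic anhydride, CC(=O)OC(C)=O
Why: DMAP-catalysed acylation of the primary allylic alcohol under weakly basic conditions completes the target without touching C8 or the enoate geometry.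

## Compound list

1 | 2,4,4-trimethylcyclohex-2-en-1-one | O=C1C(C)=CC(C)(C)CC1 | starting material
2 | (S)-2,4,4-trimethylcyclohex-2-en-1-ol | O[C@@H]1C(C)=CC(C)(C)CC1 | intermediate
3 | 1-ethoxy-1-{[(1S)-2,4,4-trimethylcyclohex-2-en-1-yl]oxy}ethene (mixed ketene acetal) | C=C(OCC)O[C@@H]1C(C)=CC(C)(C)CC1 | intermediate (not isolated)
4 | ethyl 2-[(1R)-2,6,6-trimethylcyclohex-2-en-1-yl]acetate | CCOC(=O)C[C@@H]1C(C)(C)CCC=C1C | intermediate
5 | 2-[(1R)-2,6,6-trimethylcyclohex-2-en-1-yl]acetaldehyde | O=CC[C@@H]1C(C)(C)CCC=C1C | intermediate
6 | methyl (E)-4-oxobut-2-enoate | COC(=O)/C=C/C=O | starting material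
7 | trivalent iron enolate of methyl (2R)-4-oxo-2-[(1R,2R)-1,3,3-trimethyl-2-(2-oxoethyl)cyclohexyl]butanoate (drawn as the enolate anion) | COC(=O)[C@H](C=C[O-])[C@]1(C)CCCC(C)(C)[C@H]1CC=O | intermediate (not isolated)
8 | methyl (1R,2R,3S,4aR,8aR)-2-formyl-3-hydroxy-5,5,8a-trimethyldecahydronaphthalene-1-carboxylate | COC(=O)[C@@H]1[C@@H](C=O)[C@@H](O)C[C@@H]2C(C)(C)CCC[C@@]12C | intermediate
9 | methyl (1R,2S,3S,4aR,8aR)-3-hydroxy-2-(hydroxymethyl)-5,5,8a-trimethyldecahydronaphthalene-1-carboxylate | COC(=O)[C@@H]1[C@@H](CO)[C@@H](O)C[C@@H]2C(C)(C)CCC[C@@]12C | intermediate (not isolated)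
10 | (3aS,4S,5aR,9aR,9bR)-4-hydroxy-6,6,9a-trimethyldecahydronaphtho[1,2-c]furan-1(3H)-one | O=C1OC[C@H]2[C@@H](O)C[C@@H]3C(C)(C)CCC[C@@]3(C)[C@H]12 | intermediate
11 | triethylammonium salt of the C7 O-[N-(methoxycarbonyl)sulfamate] of 10 | O=C1OC[C@H]2[C@@H](OS(=O)(=O)[N-]C(=O)OC)C[C@@H]3C(C)(C)CCC[C@@]3(C)[C@H]12.CC[NH+](CC)CC | intermediate (not isolated)
12 | (3aS,5aR,9aR,9bR)-6,6,9a-trimethyl-3a,5a,6,7,8,9,9a,9b-octahydronaphtho[1,2-c]furan-1(3H)-one | O=C1OC[C@H]2C=C[C@@H]3C(C)(C)CCC[C@@]3(C)[C@H]12 | intermediate
13 | (3aS,5aR,9aR,9bR)-6,6,9a-trimethyl-1,3,3a,5a,6,7,8,9,9a,9b-decahydronaphtho[1,2-c]furan-1-ol (both anomers) | OC1OC[C@H]2C=C[C@@H]3C(C)(C)CCC[C@@]3(C)[C@H]12 | intermediate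
14 | (1R,2S,4aR,8aR)-2-(hydroxymethyl)-5,5,8a-trimethyl-1,2,4a,5,6,7,8,8a-octahydronaphthalene-1-carbaldehyde | O=C[C@@H]1[C@@H](CO)C=C[C@@H]2C(C)(C)CCC[C@@]12C | intermediate (not isolated)
15 | [(1R,2S,4aR,8aS)-1-ethenyl-5,5,8a-trimethyl-1,2,4a,5,6,7,8,8a-octahydronaphthalen-2-yl]methanol | C=C[C@@H]1[C@@H](CO)C=C[C@@H]2C(C)(C)CCC[C@@]12C | intermediate
16 | (1R,2S,4aR,8aS)-1-ethenyl-5,5,8a-trimethyl-1,2,4a,5,6,7,8,8a-octahydronaphthalene-2-carbaldehyde | C=C[C@@H]1[C@@H](C=O)C=C[C@@H]2C(C)(C)CCC[C@@]12C | intermediate (not isolated)
17 | (1R,2S,4aR,8aS)-1-ethenyl-5,5,8a-trimethyl-1,2,4a,5,6,7,8,8a-octahydronaphthalene-2-carboxylic acid | C=C[C@@H]1[C@@H](C(=O)O)C=C[C@@H]2C(C)(C)CCC[C@@]12C | intermediate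
18 | methyl (1R,2S,4aR,8aS)-1-ethenyl-5,5,8a-trimethyl-1,2,4a,5,6,7,8,8a-octahydronaphthalene-2-carboxylate | C=C[C@@H]1[C@@H](C(=O)OC)C=C[C@@H]2C(C)(C)CCC[C@@]12C | intermediate
19 | methyl 4-hydroxybut-2-ynoate | COC(=O)C#CCO | starting material
20 | methyl (2Z)-4-hydroxy-3-iodobut-2-enoate | COC(=O)/C=C(\I)CO | intermediate
21 | methyl (1R,2S,4aR,8aS)-1-[2-(9-borabicyclo[3.3.1]nonan-9-yl)ethyl]-5,5,8a-trimethyl-1,2,4a,5,6,7,8,8a-octahydronaphthalene-2-carboxylate | C1CCC2CCCC1B2CC[C@@H]3[C@@H](C(=O)OC)C=C[C@@H]4C(C)(C)CCC[C@@]34C | intermediate (not isolated)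
22 | methyl (1R,2S,4aR,8aS)-1-[(3E)-3-(hydroxymethyl)-5-methoxy-5-oxopent-3-en-1-yl]-5,5,8a-trimethyl-1,2,4a,5,6,7,8,8a-octahydronaphthalene-2-carboxylate | COC(=O)/C=C(\CC[C@@H]1[C@@H](C(=O)OC)C=C[C@@H]2C(C)(C)CCC[C@@]12C)CO | intermediate
23 | methyl (1R,2S,4aR,8aS)-1-[(3E)-3-(acetoxymethyl)-5-methoxy-5-oxopent-3-en-1-yl]-5,5,8a-trimethyl-1,2,4a,5,6,7,8,8a-octahydronaphthalene-2-carboxylate (CNP0190145.1) | COC(=O)/C=C(\CC[C@@H]1[C@@H](C(=O)OC)C=C[C@@H]2C(C)(C)CCC[C@@]12C)COC(C)=O | target

## Step count and least certain steps

Total: 13 steps. Longest linear sequence: 12 steps (steps 1 to 10, 12 and 13); step 11 is a one-step branch.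

**Step 4 (key step).** The C10 radical may be reduced before it adds, or may add with poor regioselectivity, because the ester of 6 also activates the acceptor and the radical is hindered. Poor facial selectivity at C10 is the second weakness. Fallback: from 5, the same annulation with (E)-4,4-dimethoxybut-2-enal (COC(OC)/C=C/C=O) has only one activating group, so addition can occur only β to the formyl group, at the price of a less electrophilic acceptor. It would give the hydroxy aldehyde acetal F1. NaBH4 would give the diol acetal F2, acid (CSA, CH2Cl2) would close the C17 oxygen onto C11 as the cyclic methyl acetal F3, Burgess dehydration would give the unsaturated cyclic acetal F4, and aqueous acetic acid would hydrolyse it to 13, where the route is rejoined.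

**Step 6.** Regiocontrol of the elimination may be lost: if the aldol step delivers the other C7 epimer, or if the sulfamate ionises, hydrogen is lost from C8 and the alkene forms at C7=C8. Fallback, independent of the C7 configuration: from 10, Dess–Martin oxidation to the keto lactone F5; kinetic deprotonation of the C6 methylene (KHMDS, −78 °C) and trapping with PhNTf2 to the enol triflate F6; reduction of the triflate (Pd(OAc)2, PPh3, HCO2H, Bu3N, DMF) to 12.

**Step 12.** Transmetalation of the β-branched alkylborane may be slow, leaving time for protodeboronation or for the aqueous base to epimerise C8 or move C6=C7 into conjugation. Fallback, a base-free Negishi coupling: from 18, hydroboration with 9-BBN and oxidation (NaBO3) to the primary alcohol F7, which is iodinated at once (I2, PPh3, imidazole) to the iodide F8 because it can close onto C17. Zinc insertion (Zn, LiCl, THF) gives the alkylzinc iodide F9, which is coupled (Pd(OAc)2, SPhos, THF) with the silyl ether F10, made from 20 with TBSCl and imidazole. The product is the silyl ether F11, and HF·pyridine then gives 22.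

**Step 8.** Methylenation at the hindered C11 may be sluggish, with epimerisation at C9 through the open aldehyde under the basic ylide. Fallback, a Peterson olefination with a less basic nucleophile: from 13, Me3SiCH2MgCl adds to the open aldehyde to give the β-hydroxysilane F12, and KH in THF eliminates silanolate to give 15.

**Step 2.** The rearrangement may be slow because the new bond forms next to the quaternary carbon, so that acid-promoted loss of water from 2 competes. Fallback, the neutral Eschenmoser–Claisen rearrangement: from 2, N,N-dimethylacetamide dimethyl acetal in xylene at 140 °C gives the amide F13, which Cp2Zr(H)Cl in THF reduces to 5.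

## Further compounds

F1 | step 4 | 1-(dimethoxymethyl)-3-hydroxy-5,5,8a-trimethyldecahydronaphthalene-2-carbaldehyde, configured as 8 | COC(OC)[C@@H]1[C@@H](C=O)[C@@H](O)C[C@@H]2C(C)(C)CCC[C@@]12C
F2 | step 4 | 1-(dimethoxymethyl)-2-(hydroxymethyl)-5,5,8a-trimethyldecahydronaphthalen-3-ol, configured as 9 | COC(OC)[C@@H]1[C@@H](CO)[C@@H](O)C[C@@H]2C(C)(C)CCC[C@@]12C
F3 | step 4 | 1-methoxy-6,6,9a-trimethyldodecahydronaphtho[1,2-c]furan-4-ol, configured as 10 (both anomers) | COC1OC[C@H]2[C@@H](O)C[C@@H]3C(C)(C)CCC[C@@]3(C)[C@H]12
F4 | step 4 | 1-methoxy-6,6,9a-trimethyl-1,3,3a,5a,6,7,8,9,9a,9b-decahydronaphtho[1,2-c]furan, configured as 12 (both anomers) | COC1OC[C@H]2C=C[C@@H]3C(C)(C)CCC[C@@]3(C)[C@H]12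
F5 | step 6 | 6,6,9a-trimethyloctahydronaphtho[1,2-c]furan-1,4(3H,3aH)-dione, configured as 10 | O=C1OC[C@H]2C(=O)C[C@@H]3C(C)(C)CCC[C@@]3(C)[C@H]12
F6 | step 6 | 6,6,9a-trimethyl-1-oxo-1,3,3a,5a,6,7,8,9,9a,9b-decahydronaphtho[1,2-c]furan-4-yl trifluoromethanesulfonate, configured as 12 | O=C1OC[C@H]2C(OS(=O)(=O)C(F)(F)F)=C[C@@H]3C(C)(C)CCC[C@@]3(C)[C@H]12
F7 | step 12 | methyl 1-(2-hydroxyethyl)-5,5,8a-trimethyl-1,2,4a,5,6,7,8,8a-octahydronaphthalene-2-carboxylate, configured as 18 | OCC[C@@H]1[C@@H](C(=O)OC)C=C[C@@H]2C(C)(C)CCC[C@@]12C
F8 | step 12 | methyl 1-(2-iodoethyl)-5,5,8a-trimethyl-1,2,4a,5,6,7,8,8a-octahydronaphthalene-2-carboxylate, configured as 18 | ICC[C@@H]1[C@@H](C(=O)OC)C=C[C@@H]2C(C)(C)CCC[C@@]12C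
F9 | step 12 | alkylzinc iodide from F8 (not isolated) | I[Zn]CC[C@@H]1[C@@H](C(=O)OC)C=C[C@@H]2C(C)(C)CCC[C@@]12C
F10 | step 12 | methyl (2Z)-4-[(tert-butyldimethylsilyl)oxy]-3-iodobut-2-enoate | COC(=O)/C=C(\I)CO[Si](C)(C)C(C)(C)C
F11 | step 12 | tert-butyldimethylsilyl ether of 22 | COC(=O)/C=C(\CC[C@@H]1[C@@H](C(=O)OC)C=C[C@@H]2C(C)(C)CCC[C@@]12C)CO[Si](C)(C)C(C)(C)C
F12 | step 8 | 1-[2-(hydroxymethyl)-5,5,8a-trimethyl-1,2,4a,5,6,7,8,8a-octahydronaphthalen-1-yl]-2-(trimethylsilyl)ethanol, ring configured as 14 (both carbinol epimers) | C[Si](C)(C)CC(O)[C@@H]1[C@@H](CO)C=C[C@@H]2C(C)(C)CCC[C@@]12C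
F13 | step 2 | N,N-dimethyl-2-[(1R)-2,6,6-trimethylcyclohex-2-en-1-yl]acetamide | CN(C)C(=O)C[C@@H]1C(C)(C)CCC=C1C
A1 | alternative 1 | trans-5,5,8a-trimethyl-4a,5,6,7,8,8a-hexahydronaphthalen-2(1H)-one | C1C(=O)C=C[C@@H]2C(C)(C)CCC[C@@]12C
A2 | alternative 1 | (E)-3,3,7-trimethyl-9-oxodec-7-enal | O=CCC(C)(C)CCC/C(C)=C/C(C)=O
A3 | alternative 2 | trans-2-bromo-1-(but-3-enyl)-5,5,8a-trimethyl-4a,5,6,7,8,8a-hexahydronaphthalene | C=CCCC1=C(Br)C=C[C@@H]2C(C)(C)CCC[C@@]12C
A4 | alternative 2 | trans-3-(but-3-enyl)-3a,7,7-trimethyl-3a,4,5,6,7,7a-hexahydro-1H-indene | C=CCCC1=CC[C@@H]2C(C)(C)CCC[C@@]12C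
A5 | alternative 3 | methyl 1-(but-3-enyl)-5,5,8a-trimethyl-3-oxo-1,2,3,5,6,7,8,8a-octahydronaphthalene-2-carboxylate | C=CCC[C@@H]1[C@@H](C(=O)OC)C(=O)C=C2C(C)(C)CCC[C@@]12C
A6 | alternative 3 | trimethyl[(2,6,6-trimethylcyclohex-1-en-1-yl)oxy]silane | CC1=C(O[Si](C)(C)C)C(C)(C)CCC1
A7 | alternative 3 | methyl 2-acetylhepta-2,6-dienoate (alkene geometry not defined) | C=CCCC=C(C(C)=O)C(=O)OC
A8 | alternative 3 | 2,2,6-trimethylcyclohexanone | CC1CCCC(C)(C)C1=O
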